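**Plan**

- Retrosynthesis: the C-2 hydroxyl of quinone ring B goes back to an ethyl enol ether and the quinone to a para-methoxyphenol. Ring B is then cut at three bonds (C-3/C-4, C-4/C-5, C-1/C-6) into a terminal alkyne (C-5, C-6, carrying the chroman), one CO ligand (C-4) and an alkenyl(methoxy)carbene chromium complex (C-1, C-2, C-3 with its prenyl group).
- Enabling feature: in ring B the carbonyl carbons C-1 and C-4 are para, C-4 lies between the prenyl-bearing C-3 and the chromanyl-bearing C-5, C-6 is the only ring CH, and C-2 carries oxygen. This is the pattern a Dötz benzannulation produces: CO captured between an alkyne carbon and an alkenyl β-carbon, the terminal alkyne CH next to the carbene carbon, and an α-oxygenated alkenyl carbene.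
- Forward order: ring A is prenylated, ring C is closed by oxa-Michael/aldol annulation, and the chromene acid is hydrogenated and homologated to alkyne 14. Carbene complex 22 is made from ethoxyethyne. Ring B is closed last (the C-3/C-4 bond by 6π closure of a dienylketene), then oxidised and unmasked.
- Stereochemistry: the single stereocentre (C-3 of the chroman, R) comes from the ruthenium–BINAP hydrogenation of acid 10 in step 6 and is carried through unchanged.

Key step: step 13

Assumption: the R enantiomer of BINAP is taken to be the one that delivers hydrogen to the face of 10 that gives the 3S acid 11; if the sense of induction proves opposite, the S ligand is used and nothing else changes.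

**Route**

Step 1
Reactants: 1 3,5-dimethoxyphenol
Product: 2 (3,5-dimethoxyphenoxy)triisopropylsilane
Conditions: TIPSCl, imidazole, DMF, rt
Reagents that add atoms: chlorotriisopropylsilane (TIPSCl), CC(C)[Si](Cl)(C(C)C)C(C)C
Why: Imidazole-promoted silylation of a phenol; the bulky, non-coordinating triisopropylsilyl ether is chosen so that the next lithiation is steered to C-4, between the two methoxy groups.

Step 2
Reactants: 2 (3,5-dimethoxyphenoxy)triisopropylsilane; 3 1-bromo-3-methylbut-2-ene (prenyl bromide)
Product: 6 3,5-dimethoxy-4-(3-methylbut-2-en-1-yl)phenol, via aryllithium 4 (not isolated), via prenylated silyl ether 5 (not isolated)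
Conditions: nBuLi (1.1 equiv), THF, 0 °C to rt; CuBr·SMe2 (10 mol%), 3 (0.95 equiv), −78 °C to rt; then TBAF, rt
Reagents that add atoms: none
Why: Directed ortho-metalation should occur at the carbon flanked by both methoxy groups because the bulky silyl ether does not direct, the aryllithium is alkylated at the primary carbon of the allylic bromide (kept limiting so that none is left for O-alkylation), and fluoride then cleaves the aryl silyl ether in the same flask.

Step 3
Reactants: 6 3,5-dimethoxy-4-(3-methylbut-2-en-1-yl)phenol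
Product: 7 6-hydroxy-2,4-dimethoxy-3-(3-methylbut-2-en-1-yl)benzaldehyde
Conditions: (CH2O)n, MgCl2, Et3N, MeCN, reflux
Reagents that add atoms: paraformaldehyde (formaldehyde), C=O
Why: Magnesium-phenoxide-mediated ortho-formylation (Casnati–Skattebøl) delivers formaldehyde only ortho to the phenol, the two ortho positions of symmetric 6 are equivalent, and the conditions are neutral enough for the prenyl group.

Step 4
Reactants: 7 6-hydroxy-2,4-dimethoxy-3-(3-methylbut-2-en-1-yl)benzaldehyde; 8 prop-2-enal (acrolein)
Product: 9 5,7-dimethoxy-6-(3-methylbut-2-en-1-yl)-2H-chromene-3-carbaldehyde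
Conditions: K2CO3, 1,4-dioxane, reflux
Reagents that add atoms: none
Why: Oxa-Michael addition of the phenoxide to acrolein followed by intramolecular aldol condensation onto the neighbouring aldehyde closes the pyran ring C as the 2H-chromene-3-carbaldehyde, a standard annulation of salicylaldehydes.

Step 5
Reactants: 9 5,7-dimethoxy-6-(3-methylbut-2-en-1-yl)-2H-chromene-3-carbaldehyde
Product: 10 5,7-dimethoxy-6-(3-methylbut-2-en-1-yl)-2H-chromene-3-carboxylic acid
Conditions: Ag2O, aq. NaOH, EtOH, rt; then 1 M HCl to pH 3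
Reagents that add atoms: sodium hydroxide (aqueous), [Na+].[OH-]
Why: Silver oxide oxidation of an enal to the enoic acid uses no electrophilic halogen, so the very electron-rich ring A and the prenyl alkene should be left alone.

Step 6
Reactants: 10 5,7-dimethoxy-6-(3-methylbut-2-en-1-yl)-2H-chromene-3-carboxylic acid
Product: 11 (3S)-5,7-dimethoxy-6-(3-methylbut-2-en-1-yl)-3,4-dihydro-2H-chromene-3-carboxylic acid
Conditions: Ru(OAc)2[(R)-BINAP] (1 mol%), H2 (4 atm), MeOH, 25 °C
Reagents that add atoms: none
Why: Carboxylate-directed asymmetric hydrogenation of a 2-alkyl-3-arylpropenoic acid with a BINAP ruthenium dicarboxylate sets C-3 by face-selective hydrogen delivery inside the chelated ruthenium carboxylate, while the isolated trisubstituted prenyl alkene cannot chelate and should not be reduced.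

Step 7
Reactants: 11 (3S)-5,7-dimethoxy-6-(3-methylbut-2-en-1-yl)-3,4-dihydro-2H-chromene-3-carboxylic acid
Product: 12 [(3R)-5,7-dimethoxy-6-(3-methylbut-2-en-1-yl)-3,4-dihydro-2H-chromen-3-yl]methanol
Conditions: LiAlH4, THF, 0 °C to rt; then H2O, aq. NaOH
Reagents that add atoms: none
Why: LiAlH4 reduction of a carboxylic acid to the primary alcohol goes through the non-enolisable carboxylate and, unlike a borane, leaves the prenyl alkene untouched (the descriptor changes to R only through the priority rules).

Step 8
Reactants: 12 [(3R)-5,7-dimethoxy-6-(3-methylbut-2-en-1-yl)-3,4-dihydro-2H-chromen-3-yl]methanol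
Product: 13 (3S)-5,7-dimethoxy-6-(3-methylbut-2-en-1-yl)-3,4-dihydro-2H-chromene-3-carbaldehyde
Conditions: Dess–Martin periodinane, pyridine, CH2Cl2, 0 °C
Reagents that add atoms: none
Why: Dess–Martin oxidation gives the aldehyde under buffered, near-neutral conditions at low temperature, which should keep the α-stereocentre of this β-aryloxy aldehyde intact; 13 is used at once.

Step 9
Reactants: 13 (3S)-5,7-dimethoxy-6-(3-methylbut-2-en-1-yl)-3,4-dihydro-2H-chromene-3-carbaldehyde
Product: 14 (3R)-3-ethynyl-5,7-dimethoxy-6-(3-methylbut-2-en-1-yl)-3,4-dihydro-2H-chromene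
Conditions: dimethyl (1-diazo-2-oxopropyl)phosphonate, K2CO3, MeOH, 0 °C to rt
Reagents that add atoms: dimethyl (1-diazo-2-oxopropyl)phosphonate (Ohira–Bestmann reagent), COP(=O)(OC)C(=[N+]=[N-])C(C)=O
Why: Seyferth–Gilbert homologation in the Ohira–Bestmann variant converts the aldehyde into the terminal alkyne through a diazoalkene and the 1,2-hydrogen shift of an alkylidene carbene, under carbonate/methanol conditions that α-branched aldehydes generally tolerate.

Step 10
Reactants: 15 ethoxyethyne; 3 1-bromo-3-methylbut-2-ene (prenyl bromide)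
Product: 17 1-ethoxy-5-methylhex-4-en-1-yne, via lithium ethoxyacetylide 16 (not isolated)
Conditions: nBuLi, THF, −78 °C; then DMPU, 3, −78 °C to rt
Reagents that add atoms: none
Why: SN2 alkylation of lithium ethoxyacetylide by a reactive primary allylic bromide in THF/DMPU should give the 1-ethoxyalkyne at the unhindered carbon of the prenyl unit.

Step 11
Reactants: 17 1-ethoxy-5-methylhex-4-en-1-yne
Product: 18 tributyl[(1E)-1-ethoxy-5-methylhexa-1,4-dien-1-yl]stannane
Conditions: Bu3SnH, Pd(PPh3)4 (2 mol%), THF, 0 °C
Reagents that add atoms: tributylstannane, CCCC[SnH](CCCC)CCCC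
Why: Palladium-catalysed syn-hydrostannation of a 1-alkoxyalkyne places tin on the oxygen-bearing carbon and hydrogen on the β-carbon, giving the (E)-α-stannyl enol ether as a geometrically defined precursor of the α-alkoxyalkenyl anion.

Step 12
Reactants: 18 tributyl[(1E)-1-ethoxy-5-methylhexa-1,4-dien-1-yl]stannane; 19 hexacarbonylchromium Cr(CO)6
Product: 22 pentacarbonyl[(2Z)-2-ethoxy-1-methoxy-6-methylhepta-2,5-dien-1-ylidene]chromium, via alkenyllithium 20 (not isolated), via lithium acylchromate 21 (not isolated)
Conditions: nBuLi, THF, −78 °C; Cr(CO)6, THF, −78 °C to rt; solvent exchange; Me3OBF4, CH2Cl2, 0 °C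
Reagents that add atoms: trimethyloxonium tetrafluoroborate, C[O+](C)C.F[B-](F)(F)F
Why: Fischer carbene synthesis, in which tin–lithium exchange with retention gives the α-ethoxyalkenyllithium, this adds to a carbonyl ligand of Cr(CO)6, and O-methylation of the acylchromate with the Meerwein salt gives the alkenyl(methoxy)carbene complex, as known for lithiated cyclic enol ethers.

Step 13
Reactants: 22 pentacarbonyl[(2Z)-2-ethoxy-1-methoxy-6-methylhepta-2,5-dien-1-ylidene]chromium; 14 (3R)-3-ethynyl-5,7-dimethoxy-6-(3-methylbut-2-en-1-yl)-3,4-dihydro-2H-chromene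
Product: 25 6-[(3R)-5,7-dimethoxy-6-(3-methylbut-2-en-1-yl)-3,4-dihydro-2H-chromen-3-yl]-3-ethoxy-4-methoxy-2-(3-methylbut-2-en-1-yl)phenol, via tricarbonylchromium dienylketene complex 23 (not isolated), via tricarbonylchromium phenol complex 24 (not isolated)
Conditions: 22 (1.5 equiv), 14 (1.0 equiv), THF (degassed, 0.05 M), 50 °C; then air, rt
Reagents that add atoms: none
Why: In this Dötz benzannulation, loss of one CO from 22 lets the terminal alkyne insert into the Cr=C bond with its CH terminus bonding to the carbene carbon (future C-1), CO then inserts at the chromanyl-bearing carbon to give the η4-dienylketene 23, and its ketene carbon (future C-4) bonds to the β-carbon of the enol ether alkene (future C-3, carrying the prenyl group), after which tautomerisation gives arene complex 24 and air releases phenol 25. The closest known reaction type is the benzannulation of alkenyl(alkoxy)carbene chromium complexes with terminal alkynes, including complexes of cyclic α-alkoxyalkenyl (enol ether) carbenes. Ring B is closed as a six-membered carbocycle by a thermal disrotatory 6π electrocyclic closure of the metal-bound dienylketene. No new stereocentre is formed and the propargylic centre of 14 is not touched, so its R configuration is carried over. The step needs regioselective alkyne insertion, secured by the terminal alkyne (the bulky chromanyl group ends up next to the CO-derived carbon); it needs phenol formation over cyclopentannulation, secured by the chromium/alkoxy/THF combination and the hydrogen on the alkenyl β-carbon; and it needs reaction at the alkyne only, since the two trisubstituted prenyl alkenes should not react with the carbene complex at 50 °C.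

Step 14
Reactants: 25 6-[(3R)-5,7-dimethoxy-6-(3-methylbut-2-en-1-yl)-3,4-dihydro-2H-chromen-3-yl]-3-ethoxy-4-methoxy-2-(3-methylbut-2-en-1-yl)phenol
Product: 26 5-[(3R)-5,7-dimethoxy-6-(3-methylbut-2-en-1-yl)-3,4-dihydro-2H-chromen-3-yl]-2-ethoxy-3-(3-methylbut-2-en-1-yl)cyclohexa-2,5-diene-1,4-dione
Conditions: PhI(OAc)2 (1.1 equiv), MeCN/H2O 4:1, 0 °C
Reagents that add atoms: water, O
Why: Hypervalent-iodine oxidation of a para-methoxyphenol to the para-quinone (phenol ligation to iodine, attack of water at the methoxy-bearing para carbon, loss of methanol) is selective for the free phenol ring, so ring A, the ethyl enol ether and the prenyl groups should survive.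

Step 15
Reactants: 26 5-[(3R)-5,7-dimethoxy-6-(3-methylbut-2-en-1-yl)-3,4-dihydro-2H-chromen-3-yl]-2-ethoxy-3-(3-methylbut-2-en-1-yl)cyclohexa-2,5-diene-1,4-dione
Product: 27 5-[(3R)-5,7-dimethoxy-6-(3-methylbut-2-en-1-yl)-3,4-dihydro-2H-chromen-3-yl]-2-hydroxy-3-(3-methylbut-2-en-1-yl)cyclohexa-2,5-diene-1,4-dione (CNP0241224.1)
Conditions: LiOH (aq. 1 M, 3 equiv), THF, 0 °C; then 1 M HCl to pH 3, 0 °C
Reagents that add atoms: lithium hydroxide (aqueous), [Li+].[OH-]
Why: Hydrolysis of a 2-alkoxy-1,4-benzoquinone is a vinylogous ester saponification (addition of hydroxide at C-2, loss of ethoxide) driven by formation of the stabilised hydroxyquinone anion, and at 0 °C it should leave the C-3 stereocentre of the chroman alone.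

**Compound list**

1 | 3,5-dimethoxyphenol | COc1cc(O)cc(OC)c1 | starting material
2 | (3,5-dimethoxyphenoxy)triisopropylsilane | COc1cc(O[Si](C(C)C)(C(C)C)C(C)C)cc(OC)c1 | intermediate
3 | 1-bromo-3-methylbut-2-ene (prenyl bromide) | CC(C)=CCBr | starting material
4 | [2,6-dimethoxy-4-(triisopropylsilyloxy)phenyl]lithium | [Li]c1c(OC)cc(O[Si](C(C)C)(C(C)C)C(C)C)cc1OC | intermediate
5 | [3,5-dimethoxy-4-(3-methylbut-2-en-1-yl)phenoxy]triisopropylsilane | COc1cc(O[Si](C(C)C)(C(C)C)C(C)C)cc(OC)c1CC=C(C)C | intermediate
6 | 3,5-dimethoxy-4-(3-methylbut-2-en-1-yl)phenol | COc1cc(O)cc(OC)c1CC=C(C)C | intermediate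
7 | 6-hydroxy-2,4-dimethoxy-3-(3-methylbut-2-en-1-yl)benzaldehyde | COc1cc(O)c(C=O)c(OC)c1CC=C(C)C | intermediate
8 | prop-2-enal (acrolein) | C=CC=O | starting material
9 | 5,7-dimethoxy-6-(3-methylbut-2-en-1-yl)-2H-chromene-3-carbaldehyde | COc1cc2c(c(OC)c1CC=C(C)C)C=C(C=O)CO2 | intermediate
10 | 5,7-dimethoxy-6-(3-methylbut-2-en-1-yl)-2H-chromene-3-carboxylic acid | COc1cc2c(c(OC)c1CC=C(C)C)C=C(C(=O)O)CO2 | intermediate
11 | (3S)-5,7-dimethoxy-6-(3-methylbut-2-en-1-yl)-3,4-dihydro-2H-chromene-3-carboxylic acid | COc1cc2c(c(OC)c1CC=C(C)C)C[C@H](C(=O)O)CO2 | intermediate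
12 | [(3R)-5,7-dimethoxy-6-(3-methylbut-2-en-1-yl)-3,4-dihydro-2H-chromen-3-yl]methanol | COc1cc2c(c(OC)c1CC=C(C)C)C[C@H](CO)CO2 | intermediate
13 | (3S)-5,7-dimethoxy-6-(3-methylbut-2-en-1-yl)-3,4-dihydro-2H-chromene-3-carbaldehyde | COc1cc2c(c(OC)c1CC=C(C)C)C[C@H](C=O)CO2 | intermediate
14 | (3R)-3-ethynyl-5,7-dimethoxy-6-(3-methylbut-2-en-1-yl)-3,4-dihydro-2H-chromene | COc1cc2c(c(OC)c1CC=C(C)C)C[C@H](C#C)CO2 | intermediate
15 | ethoxyethyne | CCOC#C | starting material
16 | lithium ethoxyacetylide | CCOC#C[Li] | intermediate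
17 | 1-ethoxy-5-methylhex-4-en-1-yne | CCOC#CCC=C(C)C | intermediate
18 | tributyl[(1E)-1-ethoxy-5-methylhexa-1,4-dien-1-yl]stannane | CCCC[Sn](CCCC)(CCCC)/C(OCC)=C/CC=C(C)C | intermediate
19 | hexacarbonylchromium Cr(CO)6 | O=C=[Cr](=C=O)(=C=O)(=C=O)(=C=O)=C=O | starting material
20 | [(1Z)-1-ethoxy-5-methylhexa-1,4-dien-1-yl]lithium | [Li]/C(OCC)=C/CC=C(C)C | intermediate
21 | lithium pentacarbonyl[(2Z)-2-ethoxy-6-methyl-1-oxidohepta-2,5-dien-1-ylidene]chromate | [Li+].[O-]C(=[Cr](=C=O)(=C=O)(=C=O)(=C=O)=C=O)/C(OCC)=C/CC=C(C)C | intermediate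
22 | pentacarbonyl[(2Z)-2-ethoxy-1-methoxy-6-methylhepta-2,5-dien-1-ylidene]chromium | COC(=[Cr](=C=O)(=C=O)(=C=O)(=C=O)=C=O)/C(OCC)=C/CC=C(C)C | intermediate
23 | tricarbonylchromium η4 complex of the dienylketene (ketene carbon attached to the chroman-bearing carbon; drawn as ligand plus Cr(CO)3) | COc1cc2c(c(OC)c1CC=C(C)C)C[C@H](C(=C=O)/C=C(OC)\C(OCC)=C\CC=C(C)C)CO2.O=C=[Cr](=C=O)=C=O | intermediate
24 | tricarbonylchromium η6 complex of phenol 25 (drawn as ligand plus Cr(CO)3) | COc1cc2c(c(OC)c1CC=C(C)C)C[C@H](c1cc(OC)c(OCC)c(CC=C(C)C)c1O)CO2.O=C=[Cr](=C=O)=C=O | intermediate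
25 | 6-[(3R)-5,7-dimethoxy-6-(3-methylbut-2-en-1-yl)-3,4-dihydro-2H-chromen-3-yl]-3-ethoxy-4-methoxy-2-(3-methylbut-2-en-1-yl)phenol | COc1cc2c(c(OC)c1CC=C(C)C)C[C@H](c1cc(OC)c(OCC)c(CC=C(C)C)c1O)CO2 | intermediate
26 | 5-[(3R)-5,7-dimethoxy-6-(3-methylbut-2-en-1-yl)-3,4-dihydro-2H-chromen-3-yl]-2-ethoxy-3-(3-methylbut-2-en-1-yl)cyclohexa-2,5-diene-1,4-dione | COc1cc2c(c(OC)c1CC=C(C)C)C[C@H](C1=CC(=O)C(OCC)=C(CC=C(C)C)C1=O)CO2 | intermediate
27 | 5-[(3R)-5,7-dimethoxy-6-(3-methylbut-2-en-1-yl)-3,4-dihydro-2H-chromen-3-yl]-2-hydroxy-3-(3-methylbut-2-en-1-yl)cyclohexa-2,5-diene-1,4-dione | COc1cc2c(c(OC)c1CC=C(C)C)C[C@H](C1=CC(=O)C(O)=C(CC=C(C)C)C1=O)CO2 | target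

**Step count and risks**

Total step count: 15 (steps 1–9 to alkyne 14, steps 10–12 to carbene complex 22, steps 13–15 for the endgame).
Longest linear sequence: 12 steps (steps 1–9 and 13–15, from 3,5-dimethoxyphenol 1).

Steps most likely to fail:

1. Step 13. The vinylcarbene intermediate may be diverted before CO insertion and 6π closure (cyclopentannulation, furan formation, uptake of a second alkyne), and the electron-rich α-ethoxy carbene complex may decay thermally, so that the precious alkyne is consumed unproductively. The fallback sets out from alkyne 14 and comes back to the route at target 27; it builds ring B by a Moore rearrangement instead. The known reagent 3-isopropoxy-4-(tributylstannyl)cyclobut-3-ene-1,2-dione would be coupled with prenyl bromide 3 (Stille coupling, Pd(PPh3)4 and CuI as catalysts, DMF, rt) to give 3-isopropoxy-4-(3-methylbut-2-en-1-yl)cyclobut-3-ene-1,2-dione F1. Alkyne 14 would be deprotonated (nBuLi, THF, −78 °C) to its lithium acetylide F2, which should add to the ketone carbonyl of F1 next to the isopropoxy-bearing carbon (the other carbonyl is a vinylogous ester) to give the 4-alkynyl-4-hydroxycyclobutenone F3, as a mixture at the carbinol carbon. Heating F3 (toluene, 100 °C) should bring about electrocyclic opening to the enynylketene, ring closure and hydrogen transfer to give the isopropoxyquinone F4, the isopropyl analogue of 26. Hydrolysis of F4 under the conditions of step 15 would give 27.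

2. Step 9. Configuration at C-3 may be partly lost by enolisation of aldehyde 13, or by reversible β-elimination and re-addition of the aryloxide, under K2CO3/MeOH. The fallback sets out from aldehyde 13 and comes back at alkyne 14, using a base-free olefination (Corey–Fuchs). CBr4 and PPh3 (CH2Cl2, 0 °C) would give (3R)-3-(2,2-dibromoethenyl)-5,7-dimethoxy-6-(3-methylbut-2-en-1-yl)-3,4-dihydro-2H-chromene F5. nBuLi (2.2 equiv, THF, −78 °C) would then convert F5 into the lithium acetylide F6 (the same species as F2), which is protonated on aqueous work-up to 14.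

3. Step 15. Hydroxide may add in conjugate fashion at the unsubstituted C-6 of the quinone, or the base may tautomerise the quinone to a quinone methide with loss of configuration at C-3 of the chroman. The fallback sets out from 26 and comes back at 27, and cleaves the O–ethyl bond instead of the ring C–O bond under aprotic Lewis-acidic conditions. BCl3 (1.2 equiv, CH2Cl2, −78 °C) should chelate the C-1 carbonyl and the enol ether oxygen, chloride should remove the ethyl group to give the dichloroboryl enolate F7, and aqueous NaHCO3 work-up would hydrolyse F7 to 27.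

**Further compounds**

F1 | step 13 | 3-isopropoxy-4-(3-methylbut-2-en-1-yl)cyclobut-3-ene-1,2-dione | CC(C)OC1=C(CC=C(C)C)C(=O)C1=O
F2 | step 13 | lithium acetylide of 14, {[(3R)-5,7-dimethoxy-6-(3-methylbut-2-en-1-yl)-3,4-dihydro-2H-chromen-3-yl]ethynyl}lithium | COc1cc2c(c(OC)c1CC=C(C)C)C[C@H](C#C[Li])CO2
F3 | step 13 | 4-{[(3R)-5,7-dimethoxy-6-(3-methylbut-2-en-1-yl)-3,4-dihydro-2H-chromen-3-yl]ethynyl}-4-hydroxy-3-isopropoxy-2-(3-methylbut-2-en-1-yl)cyclobut-2-en-1-one (both configurations at the carbinol carbon) | COc1cc2c(c(OC)c1CC=C(C)C)C[C@H](C#CC1(O)C(OC(C)C)=C(CC=C(C)C)C1=O)CO2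
F4 | step 13 | 5-[(3R)-5,7-dimethoxy-6-(3-methylbut-2-en-1-yl)-3,4-dihydro-2H-chromen-3-yl]-2-isopropoxy-3-(3-methylbut-2-en-1-yl)cyclohexa-2,5-diene-1,4-dione | COc1cc2c(c(OC)c1CC=C(C)C)C[C@H](C1=CC(=O)C(OC(C)C)=C(CC=C(C)C)C1=O)CO2
F5 | step 9 | (3R)-3-(2,2-dibromoethenyl)-5,7-dimethoxy-6-(3-methylbut-2-en-1-yl)-3,4-dihydro-2H-chromene | COc1cc2c(c(OC)c1CC=C(C)C)C[C@H](C=C(Br)Br)CO2
F6 | step 9 | lithium acetylide of 14 (identical with F2) | COc1cc2c(c(OC)c1CC=C(C)C)C[C@H](C#C[Li])CO2
F7 | step 15 | dichloroboryl enolate of 27 (O-dichloroboryl at C-2 of the quinone) | COc1cc2c(c(OC)c1CC=C(C)C)C[C@H](C1=CC(=O)C(OB(Cl)Cl)=C(CC=C(C)C)C1=O)CO2
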